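**Plan**
1. Retrosynthetic cuts, in order: the bond from the pyran O–CH carbon to the nonenyl chain (alkenylation of a cyclic oxocarbenium ion); the ring C=C and ester C–O of the dihydropyran (O-acylation, intramolecular Horner–Wadsworth–Emmons); the lactone C–O bond together with one ring bond of the carboxyl-bearing carbinol carbon, which re-expands the cyclohexane to a cycloheptane-1,2-dione; the dione C–C bond (ring-closing metathesis, dihydroxylation, oxidation); the CH2–C(OH) bond at the ring-fusion carbinol.
2. Enabling feature: the carbon shared by the cyclohexane, the lactone and the dihydropyran carries O, C=O and two ring carbons, i.e. it is a tertiary α-hydroxy-acid carbon, and its carboxyl is esterified by the tertiary oxygen 1,4 across the cyclohexane. This is what a benzilic ester rearrangement of a cycloheptane-1,2-dione by a transannular alkoxide produces.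
3. Forward order: ring A (cyclopentane) comes from (1S,5R)-2-oxabicyclo[3.3.0]oct-6-en-3-one; a seven-membered carbocycle is closed on it and oxidised to the dione; the key step contracts it to ring B (cyclohexane) and forms ring C (lactone bridge) at once; ring D (dihydropyran) is closed by olefination; the side chain comes last.
4. Stereochemistry: everything derives from the two centres of 1 — convex-face hydroboration and kinetic enolate protonation on the bicycle, addition anti to the α-branch of the cyclopentanone, hydroxyl-directed anti reduction, the tether in the ring contraction, and axial attack on the oxocarbenium ion.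

Key step: step 15

Remark: the descriptors of the target place the nonenyl group pseudo-axial on the dihydropyran, cis to the lactone carbonyl carbon; the end-game is built for that. Compounds 1, 2, 13, 16, 25 and 32 are taken as commercial.

Step 1
Reactants: 1 (1S,5R)-2-oxabicyclo[3.3.0]oct-6-en-3-one; 2 benzyl chloromethyl ether
Product: 4 4-exo-(benzyloxymethyl) lactone, via lithium lactone enolate 3 (not isolated)
Conditions: LiN(i-Pr)2, THF, −78 °C; then 2, −78 → −40 °C
Reagents that add atoms: none
Why: Enolate alkylation of the cis-fused bicyclic lactone takes place on the convex face, so the CH2OBn group (the future pyran =CH carbon) enters exo, cis to the ring-fusion hydrogen.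

Step 2
Reactants: 4 4-exo-(benzyloxymethyl) lactone
Product: 6 4-endo-(benzyloxymethyl) lactone, via substituted lithium lactone enolate 5 (not isolated)
Conditions: LiN(i-Pr)2, THF, −78 °C; then sat. aq NH4Cl at −78 °C
Reagents that add atoms: none
Why: Kinetic protonation of the planar enolate again occurs on the convex face and so pushes the CH2OBn group to the concave face (deprotonation–kinetic protonation epimerisation), which sets the configuration of the future CHa relative to the ring fusion.

Step 3
Reactants: 6 4-endo-(benzyloxymethyl) lactone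
Product: 8 7-exo-hydroxy lactone, via B-alkyl-9-borabicyclononane 7 (not isolated)
Conditions: 9-BBN, THF, 0 °C → rt; then 30 % H2O2, pH 7 phosphate buffer, 0 °C
Reagents that add atoms: hydrogen peroxide OO
Why: syn-Hydroboration–oxidation places boron on the convex face and on the alkene carbon remote from the ring fusion and the endo side chain, and oxidation with retention gives the exo alcohol (the cyclopentanol centre of ring A).

Step 4
Reactants: 8 7-exo-hydroxy lactone
Product: 9 7-exo-silyloxy lactone
Conditions: TBSCl, imidazole, DMF, rt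
Reagents that add atoms: tert-butyldimethylsilyl chloride CC(C)(C)[Si](C)(C)Cl
Why: Standard silylation of an unhindered secondary alcohol, needed to keep this oxygen apart from the one oxidised in step 7.

Step 5
Reactants: 9 7-exo-silyloxy lactone
Product: 10 bicyclic lactol
Conditions: i-Bu2AlH, CH2Cl2, −78 °C
Reagents that add atoms: none
Why: Partial reduction of a γ-lactone stops at the tetrahedral aluminium lactolate at −78 °C and gives the lactol on work-up.

Step 6
Reactants: 10 bicyclic lactol
Product: 11 vinyl cyclopentanol
Conditions: Ph3PCH3Br, KN(SiMe3)2, THF, −78 → 0 °C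
Reagents that add atoms: methyltriphenylphosphonium bromide C[P+](c1ccccc1)(c1ccccc1)c1ccccc1.[Br-]
Why: Wittig methylenation of the open hydroxy-aldehyde form of the lactol installs the vinyl group and frees the ring hydroxyl, the cold non-stabilised ylide limiting enolisation of the α-branched β-alkoxy aldehyde.

Step 7
Reactants: 11 vinyl cyclopentanol
Product: 12 2,4-trans cyclopentanone
Conditions: Dess–Martin periodinane, NaHCO3, CH2Cl2, 0 °C → rt
Reagents that add atoms: none
Why: Buffered Dess–Martin oxidation gives the ketone without epimerising the α-centre or eliminating the β-silyloxy group.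

Step 8
Reactants: 12 2,4-trans cyclopentanone; 13 N-methoxy-N-methylacetamide
Product: 15 β-hydroxy Weinreb amide, via lithium amide enolate 14 (not isolated)
Conditions: 13, LiN(i-Pr)2, THF, −78 °C; then 12, −78 °C; aq NH4Cl
Reagents that add atoms: none
Why: Aldol-type addition of the amide enolate to the cyclopentanone occurs anti to the branched α-substituent, which puts the new tertiary hydroxyl cis to that substituent (the ring-fusion oxygen of the target).

Step 9
Reactants: 15 β-hydroxy Weinreb amide; 16 vinylmagnesium bromide
Product: 17 β-hydroxy enone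
Conditions: THF, −78 → 0 °C; inverse quench into cold aq NH4Cl
Reagents that add atoms: none
Why: Weinreb ketone synthesis, in which the chelated tetrahedral adduct prevents over-addition and collapses to the vinyl ketone only on work-up.

Step 10
Reactants: 17 β-hydroxy enone
Product: 18 anti-1,3-diol
Conditions: Me4NBH(OAc)3, MeCN/AcOH, −30 °C
Reagents that add atoms: none
Why: Evans–Saksena reduction delivers hydride from the boron bound to the tertiary hydroxyl through a chair in which the more substituted cyclopentane carbon is equatorial, which gives the 1,3-anti diol (the CH–OH centre of ring B).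

Step 11
Reactants: 18 anti-1,3-diol
Product: 19 diene mono-silyl ether
Conditions: TBSCl, imidazole, DMF, 0 °C → rt
Reagents that add atoms: tert-butyldimethylsilyl chloride CC(C)(C)[Si](C)(C)Cl
Why: The secondary allylic hydroxyl is silylated selectively because the tertiary one is too hindered, and it must stay free for step 15.

Step 12
Reactants: 19 diene mono-silyl ether
Product: 20 trans-fused bicyclo[5.3.0]decene
Conditions: second-generation Grubbs catalyst (5 mol %), CH2Cl2, 40 °C
Reagents that add atoms: none
Why: Ring-closing metathesis of two monosubstituted alkenes closes the seven-membered carbocycle with loss of ethene.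

Step 13
Reactants: 20 trans-fused bicyclo[5.3.0]decene
Product: 21 triol
Conditions: OsO4 (cat.), N-methylmorpholine N-oxide, acetone/H2O, rt
Reagents that add atoms: osmium tetroxide O=[Os](=O)(=O)=O; N-methylmorpholine N-oxide C[N+]1([O-])CCOCC1; water O
Why: Upjohn dihydroxylation of the only alkene; the configuration of the two new carbinols is irrelevant because both are oxidised next.

Step 14
Reactants: 21 triol
Product: 22 hydroxy 1,2-dione
Conditions: (COCl)2, DMSO, CH2Cl2, −78 °C; then Et3N, −78 → −30 °C
Reagents that add atoms: none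
Why: Swern oxidation converts the vicinal diol into the 1,2-dione without C–C cleavage and leaves the tertiary alcohol untouched; 22 is used crude.

Step 15
Reactants: 22 hydroxy 1,2-dione
Product: 24 bridged α-hydroxy lactone, via bridged hemiketal lithium alkoxide 23 (not isolated)
Conditions: LiN(SiMe3)2 (1.05 equiv), THF, −78 → 0 °C; aq NH4Cl
Reagents that add atoms: none
Why: Deprotonation of the tertiary hydroxyl (faster than any C–H deprotonation) lets the alkoxide add across the ring to either carbonyl of the cycloheptane-1,2-dione in a 5-exo-trig closure, giving an 8-oxabicyclo[3.2.1]octane hemiketal alkoxide such as 23; the ring carbon next to the hemiketal carbon then migrates with retention to the adjacent lithium-activated ketone carbon, so the hemiketal carbon is extruded as the lactone carbonyl and the seven-membered carbocycle contracts to the cyclohexane. The closest known reaction type is the alkoxide-induced, ring-contracting benzilic ester rearrangement of cyclic 1,2-diones, equivalent to the α-ketol shift that interconverts bicyclo[3.2.1]octane and bicyclo[2.2.2]octane ketols. Three rings are involved: the transient tetrahydrofuran ring of the hemiketal closes by 5-exo-trig addition, the six-membered carbocycle arises by the 1,2-carbon shift, and the lactone bridge of the 2-oxabicyclo[2.2.2]octan-3-one is the hemiketal ring enlarged by that same shift. The one new stereocentre, the carbinol carbon that carries the carboxyl, is fixed by the tether because the lactone can only bridge the face bearing the ring-fusion oxygen, and the migrating carbon keeps its configuration. No regioselectivity is needed, since both hemiketals and both shifts converge on 24; what is needed is that the shift outruns enolisation of the dione toward its two α-stereocentres, which the kinetic preference for O–H deprotonation, one equivalent of lithium base at low temperature and the slow enolisation of an α-silyloxy and an α-branched ketone should secure. The driving force is the exchange of a dipole-opposed 1,2-dione for an ester carbonyl and a chelated α-alkoxide.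

Step 16
Reactants: 24 bridged α-hydroxy lactone; 25 2-(diethoxyphosphoryl)propanoic acid
Product: 26 phosphonopropanoate ester
Conditions: DCC, DMAP (cat.), CH2Cl2, 0 °C → rt
Reagents that add atoms: none
Why: Steglich esterification, which for phosphono acids runs through a ketene and therefore acylates the hindered bridgehead-type tertiary alcohol.

Step 17
Reactants: 26 phosphonopropanoate ester
Product: 27 primary alcohol
Conditions: H2 (1 atm), Pd/C, EtOAc, rt
Reagents that add atoms: none
Why: Hydrogenolysis of the benzyl ether is clean because the molecule has no alkene at this stage.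

Step 18
Reactants: 27 primary alcohol
Product: 28 phosphono aldehyde
Conditions: Dess–Martin periodinane, NaHCO3, CH2Cl2, rt
Reagents that add atoms: none
Why: Dess–Martin oxidation gives the aldehyde; β-elimination of the acyloxy group is impossible because it would place a double bond at a bicyclo[2.2.2] bridgehead.

Step 19
Reactants: 28 phosphono aldehyde
Product: 29 tetracyclic unsaturated δ-lactone
Conditions: LiCl, DBU, MeCN, 0 °C → rt
Reagents that add atoms: none
Why: Intramolecular Horner–Wadsworth–Emmons olefination under Masamune–Roush conditions closes ring D, the ring enforcing the cis relation of ester and CHa on the new trisubstituted alkene.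

Step 20
Reactants: 29 tetracyclic unsaturated δ-lactone
Product: 31 lactol acetate, via diisobutylaluminium lactolate 30 (not isolated)
Conditions: i-Bu2AlH (1.1 equiv), CH2Cl2, −78 °C; then Ac2O, pyridine, DMAP, −78 → −20 °C
Reagents that add atoms: acetic anhydride CC(=O)OC(C)=O
Why: Reductive acetylation traps the aluminium lactolate of the conjugated lactone as the acetate; the bridged lactone, flanked by a quaternary carbon and a tertiary alkoxy carbon, should be reduced more slowly.

Step 21
Reactants: 32 1-nonyne
Product: 34 potassium (E)-non-1-enyltrifluoroborate, via catechol alkenylboronate 33 (not isolated)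
Conditions: catecholborane, neat, 70 °C; then aq KHF2, Et2O, rt
Reagents that add atoms: catecholborane B1Oc2ccccc2O1; potassium hydrogen difluoride [K+].[F-].F
Why: syn, anti-Markovnikov hydroboration of the terminal alkyne fixes the E geometry, and KHF2 converts the boronate into the stable trifluoroborate.

Step 22
Reactants: 31 lactol acetate; 34 potassium (E)-non-1-enyltrifluoroborate
Product: 35 bis-silyl ether of the target
Conditions: BF3·OEt2, MeCN/CH2Cl2, −40 → −20 °C
Reagents that add atoms: none
Why: Ferrier-type C-glycosylation, in which the allylic oxocarbenium ion is attacked at the acetal carbon along the pseudo-axial trajectory, anti to the ring-oxygen lone pair and clear of the vinylic methyl group, which places the alkenyl group cis to the lactone carbonyl carbon with retention of the E alkene.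

Step 23
Reactants: 35 bis-silyl ether of the target
Product: 36 CNP0127096.1
Conditions: Bu4NF, AcOH, THF, rt → 40 °C
Reagents that add atoms: none
Why: Buffered fluoride desilylation frees both secondary alcohols without opening the lactone or ionising the bis-allylic ether.

**Compound list**
1 | (1S,5R)-2-oxabicyclo[3.3.0]oct-6-en-3-one (cis-fused) | O=C1O[C@H]2CC=C[C@H]2C1 | starting material
2 | benzyl chloromethyl ether | ClCOCc1ccccc1 | starting material
3 | lithium enolate of 1 | [Li+].[O-]C1=C[C@@H]2C=CC[C@@H]2O1 | intermediate (not isolated)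
4 | 4-exo-[(benzyloxy)methyl]-2-oxabicyclo[3.3.0]oct-6-en-3-one (CH2OBn cis to H-5) | O=C1O[C@H]2CC=C[C@H]2[C@@H]1COCc3ccccc3 | intermediate
5 | lithium enolate of 4 | [Li+].[O-]C1=C(COCc3ccccc3)[C@@H]2C=CC[C@@H]2O1 | intermediate (not isolated)
6 | 4-endo-[(benzyloxy)methyl]-2-oxabicyclo[3.3.0]oct-6-en-3-one (CH2OBn cis to C-6) | O=C1O[C@H]2CC=C[C@H]2[C@H]1COCc3ccccc3 | intermediate
7 | 7-exo-(9-borabicyclo[3.3.1]nonan-9-yl) adduct of 6 | O=C1O[C@H]2C[C@H](B3C4CCCC3CCC4)C[C@H]2[C@H]1COCc5ccccc5 | intermediate (not isolated)
8 | 4-endo-[(benzyloxy)methyl]-7-exo-hydroxy-2-oxabicyclo[3.3.0]octan-3-one | O=C1O[C@H]2C[C@H](O)C[C@H]2[C@H]1COCc3ccccc3 | intermediate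
9 | 7-exo-TBS ether of 8 | O=C1O[C@H]2C[C@H](O[Si](C)(C)C(C)(C)C)C[C@H]2[C@H]1COCc3ccccc3 | intermediate
10 | lactol of 9 (anomers) | OC1O[C@H]2C[C@H](O[Si](C)(C)C(C)(C)C)C[C@H]2[C@H]1COCc3ccccc3 | intermediate
11 | 2-[1-(benzyloxy)but-3-en-2-yl]-4-(TBSO)cyclopentan-1-ol (OH cis to side chain, OTBS trans to both) | O[C@H]1C[C@H](O[Si](C)(C)C(C)(C)C)C[C@H]1[C@H](C=C)COCc2ccccc2 | intermediate
12 | 2-[1-(benzyloxy)but-3-en-2-yl]-4-(TBSO)cyclopentan-1-one (2,4-trans) | O=C1C[C@H](O[Si](C)(C)C(C)(C)C)C[C@H]1[C@H](C=C)COCc2ccccc2 | intermediate
13 | N-methoxy-N-methylacetamide | CC(=O)N(C)OC | starting material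
14 | lithium enolate of 13 | [Li+].C=C([O-])N(C)OC | intermediate (not isolated)
15 | β-hydroxy Weinreb amide (tertiary OH cis to the butenyl side chain) | O[C@]1(C[C@H](O[Si](C)(C)C(C)(C)C)C[C@H]1[C@H](C=C)COCc2ccccc2)CC(=O)N(C)OC | intermediate
16 | vinylmagnesium bromide | C=C[Mg]Br | starting material
17 | β-hydroxy vinyl ketone | O[C@]1(C[C@H](O[Si](C)(C)C(C)(C)C)C[C@H]1[C@H](C=C)COCc2ccccc2)CC(=O)C=C | intermediate
18 | 1,3-anti diol (allylic secondary alcohol) | O[C@]1(C[C@H](O[Si](C)(C)C(C)(C)C)C[C@H]1[C@H](C=C)COCc2ccccc2)C[C@@H](O)C=C | intermediate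
19 | allylic TBS ether of 18 (tertiary OH free) | O[C@]1(C[C@H](O[Si](C)(C)C(C)(C)C)C[C@H]1[C@H](C=C)COCc2ccccc2)C[C@@H](O[Si](C)(C)C(C)(C)C)C=C | intermediate
20 | 6-[(benzyloxy)methyl]-3,9-bis(TBSO)bicyclo[5.3.0]dec-4-en-1-ol (trans ring fusion) | O[C@]1(C[C@H](O[Si](C)(C)C(C)(C)C)C[C@H]1[C@H]2COCc3ccccc3)C[C@@H](O[Si](C)(C)C(C)(C)C)C=C2 | intermediate
21 | corresponding 1,4,5-triol (cis-4,5-diol) | O[C@]1(C[C@H](O[Si](C)(C)C(C)(C)C)C[C@H]1[C@H]2COCc3ccccc3)C[C@@H](O[Si](C)(C)C(C)(C)C)C(O)C2O | intermediate
22 | 6-[(benzyloxy)methyl]-1-hydroxy-3,9-bis(TBSO)bicyclo[5.3.0]decane-4,5-dione | O[C@]1(C[C@H](O[Si](C)(C)C(C)(C)C)C[C@H]1[C@H]2COCc3ccccc3)C[C@@H](O[Si](C)(C)C(C)(C)C)C(=O)C2=O | intermediate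
23 | lithium alkoxide of the transannular hemiketal (oxygen bridge from C-1 to C-5, ketone at C-4) | [Li+].[O-][C@@]12O[C@]3(C[C@H](O[Si](C)(C)C(C)(C)C)C[C@H]3[C@H]1COCc4ccccc4)C[C@@H](O[Si](C)(C)C(C)(C)C)C2=O | intermediate (not isolated)
24 | tricyclic α-hydroxy lactone: 2-oxabicyclo[2.2.2]octan-3-one fused to ring A, bridgehead OH | O[C@@]12C(=O)O[C@]3(C[C@H](O[Si](C)(C)C(C)(C)C)C[C@H]3[C@H]1COCc4ccccc4)C[C@H]2O[Si](C)(C)C(C)(C)C | intermediate
25 | 2-(diethoxyphosphoryl)propanoic acid | CCOP(=O)(OCC)C(C)C(=O)O | starting material
26 | 2-(diethoxyphosphoryl)propanoate of 24 (epimers at the P-bearing carbon) | CCOP(=O)(OCC)C(C)C(=O)O[C@@]12C(=O)O[C@]3(C[C@H](O[Si](C)(C)C(C)(C)C)C[C@H]3[C@H]1COCc4ccccc4)C[C@H]2O[Si](C)(C)C(C)(C)C | intermediate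
27 | debenzylated primary alcohol | CCOP(=O)(OCC)C(C)C(=O)O[C@@]12C(=O)O[C@]3(C[C@H](O[Si](C)(C)C(C)(C)C)C[C@H]3[C@H]1CO)C[C@H]2O[Si](C)(C)C(C)(C)C | intermediate
28 | phosphono aldehyde | CCOP(=O)(OCC)C(C)C(=O)O[C@@]12C(=O)O[C@]3(C[C@H](O[Si](C)(C)C(C)(C)C)C[C@H]3[C@H]1C=O)C[C@H]2O[Si](C)(C)C(C)(C)C | intermediate
29 | tetracyclic bis-lactone (ring D as 3-methyl-5,6-dihydro-2H-pyran-2-one) | O=C1O[C@@]23C(=O)O[C@]4(C[C@H](O[Si](C)(C)C(C)(C)C)C[C@H]4[C@H]2C=C1C)C[C@H]3O[Si](C)(C)C(C)(C)C | intermediate
30 | diisobutylaluminium lactolate of 29 | CC(C)C[Al](CC(C)C)OC1O[C@@]23C(=O)O[C@]4(C[C@H](O[Si](C)(C)C(C)(C)C)C[C@H]4[C@H]2C=C1C)C[C@H]3O[Si](C)(C)C(C)(C)C | intermediate (not isolated)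
31 | lactol acetate (anomers) | CC(=O)OC1O[C@@]23C(=O)O[C@]4(C[C@H](O[Si](C)(C)C(C)(C)C)C[C@H]4[C@H]2C=C1C)C[C@H]3O[Si](C)(C)C(C)(C)C | intermediate
32 | 1-nonyne | CCCCCCCC#C | starting material
33 | 2-[(E)-non-1-enyl]-1,3,2-benzodioxaborole | CCCCCCC/C=C/B1Oc2ccccc2O1 | intermediate (not isolated)
34 | potassium (E)-non-1-enyltrifluoroborate | CCCCCCC/C=C/[B-](F)(F)F.[K+] | intermediate
35 | bis-TBS ether of the target | CCCCCCC/C=C/[C@H]1O[C@@]23C(=O)O[C@]4(C[C@H](O[Si](C)(C)C(C)(C)C)C[C@H]4[C@H]2C=C1C)C[C@H]3O[Si](C)(C)C(C)(C)C | intermediate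
36 | CNP0127096.1 | CCCCCCC/C=C/[C@H]1O[C@@]23C(=O)O[C@]4(C[C@H](O)C[C@H]4[C@H]2C=C1C)C[C@H]3O | target

**Totals and risks**
Total step count: 23. Longest linear sequence: 22 steps (steps 1–20, 22, 23); step 21 is a one-step side branch.

Steps most likely to fail:

Step 22. The alkenyl group may be delivered to the face of the oxocarbenium ion turned away from the lactone bridge, which gives the epimer at the pyran carbon, or to the vinylogous position. The fallback reverses the order in which hydrogen and the alkenyl group arrive at that carbon. It sets out from 29: hydrozirconation of 32 with Cp2Zr(H)Cl and iodination gives (E)-1-iodonon-1-ene F6; t-BuLi converts it into (E)-non-1-enyllithium F7, which adds at −78 °C to the conjugated lactone carbonyl to give the alkenyl hemiketal F8. Ionic reduction (Et3SiH, BF3·OEt2, CH2Cl2, −78 °C) then sends hydride along the trajectory the carbon nucleophile had preferred, which leaves the alkenyl group cis to the lactone carbonyl carbon, and the route is rejoined at 35.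

Step 15. The 1,2-shift from the bridged hemiketal alkoxide may be too slow, so that enolisation of the dione toward its two α-centres, reversion, or silyl transfer to the new tertiary alkoxide takes over. The fallback replaces the intramolecular ester variant by the classical benzilic acid rearrangement in water, where the carboxylate forms irreversibly and no alkoxide survives next to the silyl ether. It sets out from 22: KOH in aqueous dioxane at rt (any lactone formed is saponified to the same product) gives the ring-contracted dihydroxy acid F1; lactonisation onto the tertiary hydroxyl with 2-methyl-6-nitrobenzoic anhydride, DMAP and Et3N in toluene closes the bridge, which only the isomer with carboxyl and ring-fusion hydroxyl cis can do, and rejoins the route at 24.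

Step 20. Hydride may not tell the two ester carbonyls apart, giving reduction of the bridged lactone or double reduction of the conjugated one. The fallback brings in the pyran carbon as a Weinreb amide, for which an ester-sparing reductant exists. It sets out from 24: hydrogenolysis (H2, Pd/C) gives diol F2 and Dess–Martin oxidation the hydroxy aldehyde F3; a Z-selective Horner–Wadsworth–Emmons reaction of the Still–Gennari type with N-methoxy-N-methyl-2-[bis(2,2,2-trifluoroethoxy)phosphoryl]propanamide (KN(SiMe3)2, 18-crown-6, THF, −78 °C) gives the (Z)-enamide F4; Cp2Zr(H)Cl reduces the amide to the (Z)-enal, which closes onto the tertiary hydroxyl as lactol F5; acetylation (Ac2O, pyridine, DMAP) rejoins the route at 31.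

**Further compounds**
F1 | step 15 | ring-contracted dihydroxy acid (1-hydroxycyclohexane-1-carboxylic acid with free ring-fusion OH) | O[C@]1(C[C@H](O[Si](C)(C)C(C)(C)C)C[C@H]1[C@H]2COCc3ccccc3)C[C@@H](O[Si](C)(C)C(C)(C)C)[C@]2(O)C(=O)O
F2 | step 20 | debenzylated diol of 24 | O[C@@]12C(=O)O[C@]3(C[C@H](O[Si](C)(C)C(C)(C)C)C[C@H]3[C@H]1CO)C[C@H]2O[Si](C)(C)C(C)(C)C
F3 | step 20 | hydroxy aldehyde | O[C@@]12C(=O)O[C@]3(C[C@H](O[Si](C)(C)C(C)(C)C)C[C@H]3[C@H]1C=O)C[C@H]2O[Si](C)(C)C(C)(C)C
F4 | step 20 | (Z)-N-methoxy-N,2-dimethyl enamide | O[C@@]12C(=O)O[C@]3(C[C@H](O[Si](C)(C)C(C)(C)C)C[C@H]3[C@H]1/C=C(C)\C(=O)N(C)OC)C[C@H]2O[Si](C)(C)C(C)(C)C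
F5 | step 20 | lactol (3-methyl-5,6-dihydro-2H-pyran-2-ol ring D) | OC1O[C@@]23C(=O)O[C@]4(C[C@H](O[Si](C)(C)C(C)(C)C)C[C@H]4[C@H]2C=C1C)C[C@H]3O[Si](C)(C)C(C)(C)C
F6 | step 22 | (E)-1-iodonon-1-ene | CCCCCCC/C=C/I
F7 | step 22 | (E)-non-1-enyllithium | CCCCCCC/C=C/[Li]
F8 | step 22 | 2-[(E)-non-1-enyl] hemiketal of 29 | CCCCCCC/C=C/C1(O)O[C@@]23C(=O)O[C@]4(C[C@H](O[Si](C)(C)C(C)(C)C)C[C@H]4[C@H]2C=C1C)C[C@H]3O[Si](C)(C)C(C)(C)C
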